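Take the logarithm of a conversion curve before you extrapolate it.

| flask | substrate | coupling partner | scavenger | initiator | remark | time |
|---|---|---|---|---|---|---|
| red | 0.050 M | 0.22 M | 0.050 M | 0.50 mM | run made earlier |  |
| blue | 0.050 M | 0.15 M | 0.050 M | 1 mM | run made earlier |  |
| south-west | 0.050 M | 0.150 M | 0.0500 M | 0.50 mM |  | 6.0 h |
| south-east | 0.050 M | 0.150 M | 0.100 M | 0.50 mM |  | 6.0 h |

| run | time / min | substrate / % | product / % |
|---|---|---|---|
| red | 10.0 | 95.7 | 5.4 |
| red | 20.0 | 92.3 | 9.1 |
| red | 40.0 | 84.7 | 15.1 |
| red | 60.0 | 79.6 | 20.5 |
| red | 120 | 69.1 | 30.8 |
| blue | 25.0 | 90.5 | 9.3 |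
| blue | 50.0 | 82.8 | 17.2 |
| blue | 80.0 | 76.5 | 23.5 |
| blue | 90.0 | 74.9 | 25.5 |
| blue | 120 | 70.0 | 30.4 |

(scatter of a reading: 0.5 percentage points)

- no earlier run changes the charge of scavenger; that part of a forecast is a guess

* part of the substrate that has reacted at the end, south-west
* part of the substrate that has reacted at the end, south-east
* what raising the concentration of scavenger from its lowest to its highest value here does to the part of the substrate that has reacted (changes below 5 percentage points count as none) (no change / it rises / it falls)

I carried one quantity, the dose: minus the natural logarithm of the substrate fraction left, the integral of a pseudo-first-order constant, rescaled to south-west's charges in proportion to c(coupling partner) and the square root of c(initiator). At 120 min the red run read 0.252 and the blue run 0.252, so two different recipes gave one dose. Red's dose stood at 0.156 at 60.0 min, then grew by 0.0964 h⁻¹, slower than in its first hour. Run straight on to 6.0 h, that gave south-west's dose as 0.638, or 47.2% reacted. The slope was still falling, so I held this reckoning of mine as an upper estimate for south-west. No run varied the scavenger, so I guessed no change for south-east.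

The forecast, lower than my upper estimate, gave 35% for south-west, 35% for south-east and no change, saying “I favour burn-out”.

The flasks gave 41.9% in south-west and 42.0% in south-east, so the verdict was no change, and the larger scavenger charge is not the reason for south-east's figure.

    initiator → 2 initiating radical (k = 6.50 × 10⁻⁶ s⁻¹)
    scavenger + released group → scavenged by-product (k = 0.0130 M⁻¹ s⁻¹)
    substrate + initiating radical → capped initiator + first chain carrier (k = 3.40 × 10⁵ M⁻¹ s⁻¹)
    coupling partner + first chain carrier ⇌ product + second chain carrier (K = 0.230, k = 4500 M⁻¹ s⁻¹)
    2 first chain carrier → ended chains (k = 1.80 × 10⁸ M⁻¹ s⁻¹)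
    coupling partner ⇌ dormant form (K = 1.80, k = 2.00 × 10⁻⁴ s⁻¹)
    substrate + second chain carrier → released group + first chain carrier (k = 32000 M⁻¹ s⁻¹)
    coupling partner + released group ⇌ idle adduct, settled at all times (K = 5.40 M⁻¹)

South-west's real dose was 0.543, below my 0.638. South-west stood at 41.9% at 6.0 h because of the ending of chains and the length of the run together: without the step to ended chains it reached 100%, and left until 60.0 h it reached 97.3%. Scaled to the neighbour of south-west charged with 0.26 M of coupling partner, my dose gave 66.9% and south-west's real dose 61.0%; that neighbour gave 63.5%.

The earlier runs and the new flask are simulated on assumed constants; the scatter is artificial.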